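Late in the north run the excess of right-handed substrate stands still, 23.6 % at 10.0 h and 24.9 % at 20.0 h, while the substrate keeps falling. A steady excess under a single-handed catalyst points to an exchange of hands.

the same everywhere: gas 60 mM (held); catalyst 91 µM

| flask | left-handed substrate | right-handed substrate | added ligand | remark | time |
|---|---|---|---|---|---|
| north | 0.13 M | 0.13 M | 0.065 mM | run made earlier |  |
| west | 0.13 M | 0.13 M | 0.26 mM | run made earlier |  |
| south-west | 0.20 M | 0.20 M | 0.13 mM | run made earlier |  |
| flask | 0.13 M | 0.13 M | 0.13 mM |  | 30 h |

| run | time / h | left-handed substrate / % | right-handed substrate / % |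
|---|---|---|---|
| north | 10.0 | 19.6 | 31.7 |
| north | 20.0 | 9.5 | 15.8 |
| north | 25.0 | 7.3 | 12.1 |
| north | 40.0 | 2.7 | 2.7 |
| west | 3.00 | 49.2 | 50.5 |
| west | 6.00 | 49.4 | 48.5 |
| west | 15.0 | 46.1 | 47.8 |
| west | 40.0 | 44.4 | 46.0 |
| south-west | 3.00 | 46.3 | 49.5 |
| south-west | 6.00 | 45.3 | 47.8 |
| south-west | 15.0 | 40.5 | 45.5 |
| south-west | 40.0 | 32.4 | 34.3 |

(standard deviation of a reading: 1 percentage point)

- catalyst is single-handed; left-handed substrate and right-handed substrate are mirror images of each other, charged as a racemate, each of them at the stated concentration
- at the start none of the gas is in solution
- an excess is the difference of the two amounts in percent of their sum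
- an excess is below zero if the other one leads

1. part of the left-handed substrate and right-handed substrate charged together that has reacted at 30 h
2. excess of left-handed product over right-handed product in the product at 30 h
3. excess of right-handed substrate over left-handed substrate among what is left of the two at 30 h

Let k be the first-order decay constant of the summed substrate and w the rate constant at which exchange erases an excess. Consumption feeds the excess at k·eP, and exchange, net of the shrinking remainder, drains it at (w − k)·eS. A steady eP is therefore eS times one less than w/k.

North decays at 0.0667 h⁻¹, and taking its product as purely left-handed makes w 0.335 h⁻¹. South-west, with the flask's ligand, decays at 0.0101 h⁻¹, taken here for the flask. That gives 33.1, the swap number: how many times faster hands exchange than substrate is consumed, about ten to the power 1.52.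

For the flask, this reckoning gives eS near 3.12 %. South-west reads 2.85 % at 40.0 h. One number is not enough: conversion also needs k and the time, giving 26.1 %. North's excess, standing by 10.0 h, asks for w − k of about 0.230 h⁻¹ or more, which reads as an eP in the north run of about 85.9 % or more; this reckoning carries that over to the flask.

The forecast gives 27 %, 11.6 % and 4.3 %, where “The mass balance then gives” its eP, far below this reckoning.

The flask gives 27.3 %, 98.0 % and 3.36 %.

    partner + catalyst + left-handed substrate → catalyst + left-handed product (k = 1700 L² mol⁻² min⁻¹)
    partner + catalyst + right-handed substrate → catalyst + right-handed product (k = 16.0 L² mol⁻² min⁻¹)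
    left-handed substrate ⇌ right-handed substrate (k = 0.00270 min⁻¹)
    catalyst + added ligand ⇌ idle complex, settled at all times (K = 5.60 × 10⁵ L mol⁻¹)
    gas ⇌ partner, rate k5*(csat - [partner]) (kL = 0.0380 min⁻¹)

This is a dynamic kinetic resolution: left-handed substrate turns into right-handed with a forward half-life of 4.3 h, short against 30 h. Put to this eP, the swap number estimated from the runs, 33.1, gives an eS of 3.05 %, beside the flask's 3.36 %.

In the neighbour flask with 2.2 × 10⁻⁴ M of added ligand, this reckoning takes the swap number in proportion to the added ligand in excess of the catalyst charged: west decays at 0.00252 h⁻¹, 4.01 times slower than south-west, with 4.33 times its excess of ligand, though their substrate charges differ too. That gives 109 and an eS near 0.926 %. The computed neighbour has eS 1.14 % and eP 98.1 %.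

The numbers in the tables are simulated from invented constants; noise was put on by code.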